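**Plan**
Numbering: ring C1 (CMe2), C2–C4 (CH2), C5 (C(Me)OH), C6 (C(OH) bearing the chain); chain C7–C15, then C15′–C12′ (ester carbon).
Cuts: C15=C15′ and C11=C12 (Horner–Wadsworth–Emmons), C6–C7 (acetylide onto a C6 ketone), then ring bonds C2–C3 and C4–C5 together, which releases a two-carbon alkene (C3, C4).
Enabling feature: the C5 oxygen lies 1,4 to C2 across C6 and C1, C6 is a carbinol (latent ketone) and C1 is quaternary. The atoms O(C5), C5, C6, C1 and C2 are therefore a five-membered carbonyl ylide, and the ring is a 7-oxabicyclo[2.2.1]heptan-2-one whose C5–O–C2 bridge is later unlocked by a sulfonyl group on C3.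
Forward: diazo keto aldehyde (3 steps) → oxabicycle (carbocycle and oxygen bridge formed in one step) → acetylide addition and bridge opening → removal of the sulfone → C15 dienal → C20 aldehyde → C25 ester.
Stereochemistry: C5 from the chiral dirhodium carboxylate in the cycloaddition; C6 from exo attack on the bicyclic ketone, syn to the bridge oxygen, which gives the trans diol; E alkenes from trans-hydroalumination and thermodynamically controlled olefinations.

Key step: step 4

Assumption: 6 and 18 are taken as catalogue compounds, and because the sense of induction of the chiral dirhodium carboxylate cannot be predicted with certainty, the (S)-tert-leucinate catalyst is written and its mirror image is to be used if it favours the mirror-image adduct.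

Step 1
Reactants: 1 3-hydroxy-2,2-dimethylpropanoic acid
Product: 2 1-hydroxy-2,2-dimethylpentan-3-one
Conditions: EtLi (3.5 equiv), THF–Et2O, −78 → 0 °C; inverse quench into 1 M HCl, 0 °C
Reagents that add atoms: ethyllithium, [Li]CC
Why: The dilithium salt of 1 adds one further ethyllithium at the carboxylate to give a gem-dialkoxide that survives until the acidic quench, so the ketone is released only when no organolithium is left (ketone synthesis from a lithium carboxylate and an organolithium).

Step 2
Reactants: 2 1-hydroxy-2,2-dimethylpentan-3-one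
Product: 4 2-diazo-5-hydroxy-4,4-dimethylpentan-3-one, via bis(trifluoroacetyl) derivative 3 (not isolated)
Conditions: LiN(SiMe3)2 (2.2 equiv), THF, −78 °C; CF3CO2CH2CF3 (2.4 equiv); aq. HCl work-up; then 4-acetamidobenzenesulfonyl azide, Et3N, H2O (1 equiv), MeCN, rt; then K2CO3, MeOH, 0 °C
Reagents that add atoms: 4-acetamidobenzenesulfonyl azide, CC(=O)Nc1ccc(cc1)S(=O)(=O)N=[N+]=[N-] (the two diazo nitrogens); 2,2,2-trifluoroethyl trifluoroacetate, FC(F)(F)COC(=O)C(F)(F)F (trifluoroacetyl groups of 3 only)
Why: Only the ethyl CH2 of 2 is enolisable, so C-trifluoroacetylation of its lithium enolate (the alkoxide is acylated as well) followed by Regitz-type detrifluoroacetylative diazo transfer puts the diazo group on the carbon that bears the methyl group, and brief methanolysis frees the primary alcohol.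

Step 3
Reactants: 4 2-diazo-5-hydroxy-4,4-dimethylpentan-3-one
Product: 5 4-diazo-2,2-dimethyl-3-oxopentanal
Conditions: Dess–Martin periodinane, NaHCO3, CH2Cl2, 0 °C → rt
Reagents that add atoms: none
Why: Dess–Martin oxidation converts the neopentyl primary alcohol into the aldehyde under buffered conditions that acceptor-stabilised diazo ketones tolerate, and the product has no enolisable hydrogen between its two carbonyl groups.

Step 4
Reactants: 5 4-diazo-2,2-dimethyl-3-oxopentanal; 6 1-(ethenesulfonyl)-4-methylbenzene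
Product: 8 (1R,4R,5S)-1,3,3-trimethyl-5-(4-methylbenzenesulfonyl)-7-oxabicyclo[2.2.1]heptan-2-one, via carbonyl ylide 7 (not isolated)
Conditions: Rh2(S-TCPTTL)4 [dirhodium tetrakis(N-tetrachlorophthaloyl-(S)-tert-leucinate)] (1 mol %), 6 (3 equiv), PhCF3, 0 °C, 5 added over 2 h
Reagents that add atoms: none
Why: Loss of N2 from 5 at the chiral dirhodium carboxylate gives a carbenoid at C5 that is trapped by a lone pair of the C2 aldehyde oxygen, closing the five-membered ylide ring of 7 (O, C2, C1, C6, C5) by attack of oxygen on the carbenoid carbon, and 7 then adds to the vinyl sulfone across C2 and C5. This second event is a concerted, suprafacial six-electron 1,3-dipolar cycloaddition that closes the carbocycle C1–C6 and the second oxolane ring of the 7-oxabicyclo[2.2.1]heptane at once by forming C2–C3 and C4–C5. The closest known reaction type is the tandem carbonyl-ylide formation–cycloaddition of diazo ketones that carry a second carbonyl group in a 1,4 relation, including its enantioselective variant with chiral dirhodium carboxylates. Regiochemistry follows the polarity of the ylide, the enolate-like terminus C5 (conjugated with the C6 ketone) bonding to the unsubstituted alkene carbon C4 and the oxocarbenium-like terminus C2 to the sulfonyl-bearing carbon C3. The absolute configuration at C5 and C2 is set by the ylide face that the tert-leucinate ligands leave open while the ylide is still bound to divalent rhodium, the bridge forces the two new bonds onto the same face, and the sulfonyl group should go exo because the C1 methyl group on the reacting face blocks the endo orientation (this centre is erased in steps 5–7). The step needs ylide formation to outrun the 1,2-hydride shift from the C5 methyl group and the ylide to be trapped before it dimerises or leaves the metal, which the fast five-membered closure, the quaternary C1 and the excess of electron-poor dipolarophile (inert to cyclopropanation) should secure.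

Step 5
Reactants: 8 (1R,4R,5S)-1,3,3-trimethyl-5-(4-methylbenzenesulfonyl)-7-oxabicyclo[2.2.1]heptan-2-one; 9 (2E)-3-methylpent-2-en-4-yn-1-ol
Product: 11 (2E)-5-[(1S,6R)-1,6-dihydroxy-2,2,6-trimethyl-4-(4-methylbenzenesulfonyl)cyclohex-3-en-1-yl]-3-methylpent-2-en-4-yn-1-ol, via bicyclic propargylic alkoxide 10 (not isolated)
Conditions: 9 (2.2 equiv), n-BuLi (4.4 equiv), THF, −78 → 0 °C; 8, −78 → −20 °C; then KOt-Bu (3 equiv), 0 °C → rt; aq. NH4Cl
Reagents that add atoms: none
Why: Acetylide addition to the non-enolisable C6 ketone should occur from the exo face, syn to the bridge oxygen (the usual sense for 1,3,3-trimethylbicyclo[2.2.1]heptan-2-ones, helped here by lithium coordination to the bridge oxygen), which puts the side chain cis to the C5 oxygen and so fixes the trans diol, and deprotonation next to the sulfone then expels the C2–O bond (E1cB β-elimination driven by release of bicyclic strain, open to either epimer at C3) to give the C5 alkoxide and the vinyl sulfone.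

Step 6
Reactants: 11 (2E)-5-[(1S,6R)-1,6-dihydroxy-2,2,6-trimethyl-4-(4-methylbenzenesulfonyl)cyclohex-3-en-1-yl]-3-methylpent-2-en-4-yn-1-ol
Product: 12 (2E,4E)-5-[(1R,2R,4S)-1,2-dihydroxy-2,6,6-trimethyl-4-(4-methylbenzenesulfonyl)cyclohexyl]-3-methylpenta-2,4-dien-1-ol
Conditions: NaAlH2(OCH2CH2OMe)2 (6 equiv), THF, 0 °C → rt; aq. potassium sodium tartrate
Reagents that add atoms: none
Why: The aluminate bound to the C6 oxygen should deliver hydride intramolecularly both to the triple bond (trans-hydroalumination of a propargylic alcohol, which gives the 7E alkene on hydrolysis) and to C2 of the vinyl sulfone (conjugate reduction), while the new sulfonyl-bearing centre (drawn equatorial) is of no consequence because it is erased in step 7.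

Step 7
Reactants: 12 (2E,4E)-5-[(1R,2R,4S)-1,2-dihydroxy-2,6,6-trimethyl-4-(4-methylbenzenesulfonyl)cyclohexyl]-3-methylpenta-2,4-dien-1-ol
Product: 13 (2E,4E)-5-[(1R,2R)-1,2-dihydroxy-2,6,6-trimethylcyclohexyl]-3-methylpenta-2,4-dien-1-ol
Conditions: 6 % Na(Hg), Na2HPO4, MeOH–THF, −20 → 0 °C
Reagents that add atoms: none
Why: Electron transfer from sodium amalgam cleaves the C–S bond of the secondary alkyl aryl sulfone (reductive desulfonylation) and the buffered methanol protonates the carbanion, conditions under which dienes and free alcohols are inert.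

Step 8
Reactants: 13 (2E,4E)-5-[(1R,2R)-1,2-dihydroxy-2,6,6-trimethylcyclohexyl]-3-methylpenta-2,4-dien-1-ol
Product: 14 (2E,4E)-5-[(1R,2R)-1,2-dihydroxy-2,6,6-trimethylcyclohexyl]-3-methylpenta-2,4-dienal
Conditions: activated MnO2 (20 equiv), CH2Cl2, rt, dark
Reagents that add atoms: none
Why: Activated MnO2 oxidises only the primary dienylic alcohol (allylic oxidation), since the two tertiary alcohols carry no carbinol hydrogen.

Step 9
Reactants: 14 (2E,4E)-5-[(1R,2R)-1,2-dihydroxy-2,6,6-trimethylcyclohexyl]-3-methylpenta-2,4-dienal; 15 diethyl [(2E)-3-cyano-2-methylprop-2-en-1-yl]phosphonate (sold as an E/Z mixture, which converges through the delocalised anion)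
Product: 16 (2E,4E,6E,8E)-9-[(1R,2R)-1,2-dihydroxy-2,6,6-trimethylcyclohexyl]-3,7-dimethylnona-2,4,6,8-tetraenenitrile
Conditions: 15 (1.5 equiv), NaH (1.4 equiv), THF, 0 °C; then 14, 0 °C → rt, dark
Reagents that add atoms: none
Why: Horner–Wadsworth–Emmons reaction of the enal with the nitrile-stabilised allylic phosphonate anion forms the 11E double bond under thermodynamic control, the tertiary alcohols being too weakly acidic to quench the anion, and any 13Z isomer that arises from the delocalised anion is removed by chromatography.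

Step 10
Reactants: 16 (2E,4E,6E,8E)-9-[(1R,2R)-1,2-dihydroxy-2,6,6-trimethylcyclohexyl]-3,7-dimethylnona-2,4,6,8-tetraenenitrile
Product: 17 (2E,4E,6E,8E)-9-[(1R,2R)-1,2-dihydroxy-2,6,6-trimethylcyclohexyl]-3,7-dimethylnona-2,4,6,8-tetraenal
Conditions: i-Bu2AlH (3.5 equiv), CH2Cl2, −78 °C; then wet silica gel, aq. potassium sodium tartrate
Reagents that add atoms: water, O
Why: Diisobutylaluminium hydride adds once to the nitrile to give an N-aluminated aldimine that is stable at low temperature and is hydrolysed to the aldehyde on work-up (partial nitrile reduction), two further equivalents being consumed by the hydroxyl groups.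

Step 11
Reactants: 18 methyl (2E)-4-bromo-2-methylbut-2-enoate
Product: 19 methyl (2E)-4-(diethoxyphosphoryl)-2-methylbut-2-enoate
Conditions: P(OEt)3 (1.2 equiv), neat, 120 °C, EtBr distilled off
Reagents that add atoms: triethyl phosphite, CCOP(OCC)OCC
Why: Michaelis–Arbuzov reaction of the primary allylic bromide with triethyl phosphite gives the phosphonate with retention of the E double bond.

Step 12
Reactants: 17 (2E,4E,6E,8E)-9-[(1R,2R)-1,2-dihydroxy-2,6,6-trimethylcyclohexyl]-3,7-dimethylnona-2,4,6,8-tetraenal; 19 methyl (2E)-4-(diethoxyphosphoryl)-2-methylbut-2-enoate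
Product: 20 methyl (2E,4E,6E,8E,10E,12E)-13-[(1R,2R)-1,2-dihydroxy-2,6,6-trimethylcyclohexyl]-2,7,11-trimethyltrideca-2,4,6,8,10,12-hexaenoate
Conditions: 19 (1.5 equiv), NaH (1.4 equiv), THF, 0 °C; then 17, 0 °C → rt, dark
Reagents that add atoms: none
Why: Horner–Wadsworth–Emmons reaction of the polyenal with the ester-stabilised allylic phosphonate anion should give the E double bond at C15=C15′ and keep the E-trisubstituted enoate, no stereocentre being touched.

**Compound list**
1 | 3-hydroxy-2,2-dimethylpropanoic acid | OCC(C)(C)C(=O)O | starting material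
2 | 1-hydroxy-2,2-dimethylpentan-3-one | CCC(=O)C(C)(C)CO | intermediate
3 | 6,6,6-trifluoro-2,2,4-trimethyl-3,5-dioxohexyl trifluoroacetate (not isolated) | CC(C(=O)C(F)(F)F)C(=O)C(C)(C)COC(=O)C(F)(F)F | intermediate
4 | 2-diazo-5-hydroxy-4,4-dimethylpentan-3-one | CC(=[N+]=[N-])C(=O)C(C)(C)CO | intermediate
5 | 4-diazo-2,2-dimethyl-3-oxopentanal | CC(=[N+]=[N-])C(=O)C(C)(C)C=O | intermediate
6 | 1-(ethenesulfonyl)-4-methylbenzene (4-methylphenyl vinyl sulfone) | C=CS(=O)(=O)c1ccc(C)cc1 | starting material
7 | 2,4,4-trimethyl-3-oxo-3,4-dihydro-2H-furan-1-ium-2-ide, the cyclic carbonyl ylide (not isolated) | C[C-]1[O+]=CC(C)(C)C1=O | intermediate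
8 | (1R,4R,5S)-1,3,3-trimethyl-5-(4-methylbenzenesulfonyl)-7-oxabicyclo[2.2.1]heptan-2-one (sulfonyl exo) | C[C@]12O[C@H](C(C)(C)C1=O)[C@@H](S(=O)(=O)c3ccc(C)cc3)C2 | intermediate
9 | (2E)-3-methylpent-2-en-4-yn-1-ol | OC/C=C(C)/C#C | starting material
10 | (1R,2R,4R,5S)-2-[(3E)-5-hydroxy-3-methylpent-3-en-1-yn-1-yl]-1,3,3-trimethyl-5-(4-methylbenzenesulfonyl)-7-oxabicyclo[2.2.1]heptan-2-ol (present as its dilithium alkoxide, not isolated) | OC/C=C(C)/C#C[C@@]1(O)C(C)(C)[C@H]2O[C@]1(C)C[C@@H]2S(=O)(=O)c3ccc(C)cc3 | intermediate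
11 | (2E)-5-[(1S,6R)-1,6-dihydroxy-2,2,6-trimethyl-4-(4-methylbenzenesulfonyl)cyclohex-3-en-1-yl]-3-methylpent-2-en-4-yn-1-ol | OC/C=C(C)/C#C[C@@]1(O)C(C)(C)C=C(S(=O)(=O)c2ccc(C)cc2)C[C@@]1(C)O | intermediate
12 | (2E,4E)-5-[(1R,2R,4S)-1,2-dihydroxy-2,6,6-trimethyl-4-(4-methylbenzenesulfonyl)cyclohexyl]-3-methylpenta-2,4-dien-1-ol | OC/C=C(C)/C=C/[C@@]1(O)C(C)(C)C[C@H](S(=O)(=O)c2ccc(C)cc2)C[C@@]1(C)O | intermediate
13 | (2E,4E)-5-[(1R,2R)-1,2-dihydroxy-2,6,6-trimethylcyclohexyl]-3-methylpenta-2,4-dien-1-ol | OC/C=C(C)/C=C/[C@@]1(O)C(C)(C)CCC[C@@]1(C)O | intermediate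
14 | (2E,4E)-5-[(1R,2R)-1,2-dihydroxy-2,6,6-trimethylcyclohexyl]-3-methylpenta-2,4-dienal | O=C/C=C(C)/C=C/[C@@]1(O)C(C)(C)CCC[C@@]1(C)O | intermediate
15 | diethyl [(2E)-3-cyano-2-methylprop-2-en-1-yl]phosphonate | CCOP(=O)(OCC)C/C(C)=C/C#N | starting material
16 | (2E,4E,6E,8E)-9-[(1R,2R)-1,2-dihydroxy-2,6,6-trimethylcyclohexyl]-3,7-dimethylnona-2,4,6,8-tetraenenitrile | N#C/C=C(C)/C=C/C=C(C)/C=C/[C@@]1(O)C(C)(C)CCC[C@@]1(C)O | intermediate
17 | (2E,4E,6E,8E)-9-[(1R,2R)-1,2-dihydroxy-2,6,6-trimethylcyclohexyl]-3,7-dimethylnona-2,4,6,8-tetraenal | O=C/C=C(C)/C=C/C=C(C)/C=C/[C@@]1(O)C(C)(C)CCC[C@@]1(C)O | intermediate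
18 | methyl (2E)-4-bromo-2-methylbut-2-enoate | COC(=O)/C(C)=C/CBr | starting material
19 | methyl (2E)-4-(diethoxyphosphoryl)-2-methylbut-2-enoate | COC(=O)/C(C)=C/CP(=O)(OCC)OCC | intermediate
20 | methyl (2E,4E,6E,8E,10E,12E)-13-[(1R,2R)-1,2-dihydroxy-2,6,6-trimethylcyclohexyl]-2,7,11-trimethyltrideca-2,4,6,8,10,12-hexaenoate | COC(=O)/C(C)=C/C=C/C=C(C)/C=C/C=C(C)/C=C/[C@@]1(O)C(C)(C)CCC[C@@]1(C)O | target

**Totals**
Total step count: 12. Longest linear sequence: 11 steps (steps 1–10 and 12; step 11 is a side branch).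

**Steps most likely to fail**

Step 4. What may go wrong: the 1,2-hydride shift from the C5 methyl group may compete at the carbenoid stage, or the ylide may leave the chiral metal before it meets the sulfone, so that 8 forms with low enantiomeric purity. Fallback (auxiliary control in place of catalyst control): from 5, decomposition with Rh2(OAc)4 in the presence of 1-[(R)-ethenesulfinyl]-4-methylbenzene gives diastereomeric sulfinyl cycloadducts that differ in the configuration of the bicyclic core and can be separated by chromatography. The isomer (1R,4R,5S)-1,3,3-trimethyl-5-[(R)-4-methylbenzenesulfinyl]-7-oxabicyclo[2.2.1]heptan-2-one F1 is oxidised at sulfur with mCPBA (CH2Cl2, 0 °C) to 8, where the route is rejoined.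

Step 5. What may go wrong: the bulky dilithiated enynol may add slowly to the ketone between two quaternary carbons, so that it acts as a base at the sulfonyl-bearing carbon and the bridge opens before the C6–C7 bond has formed, with loss of the facial bias. Fallback (small nucleophile first, enyne completed by cross-coupling): from 8, HC≡CMgBr (THF, 0 °C) gives (1R,2R,4R,5S)-2-ethynyl-1,3,3-trimethyl-5-(4-methylbenzenesulfonyl)-7-oxabicyclo[2.2.1]heptan-2-ol F2. KOt-Bu (THF, 0 °C → rt) then opens the bridge to (1R,2R)-2-ethynyl-1,3,3-trimethyl-5-(4-methylbenzenesulfonyl)cyclohex-4-ene-1,2-diol F3. Sonogashira coupling of F3 with the known (2E)-3-iodobut-2-en-1-ol (Pd(PPh3)4, CuI, i-Pr2NH, rt) returns to the route at 11.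

Step 9. What may go wrong: rotation about the C13–C14 bond in the delocalised phosphonate anion may give a large share of the 13Z isomer. Fallback (stereoretentive cross-coupling in place of olefination): from 14, Takai olefination (CHI3, CrCl2, THF, 0 °C) gives (1R,2R)-2-[(1E,3E,5E)-6-iodo-3-methylhexa-1,3,5-trien-1-yl]-1,3,3-trimethylcyclohexane-1,2-diol F4. Stille coupling of F4 with the known (2E)-3-(tributylstannyl)but-2-en-1-ol (Pd2(dba)3, AsPh3, NMP, rt) gives (2E,4E,6E,8E)-9-[(1R,2R)-1,2-dihydroxy-2,6,6-trimethylcyclohexyl]-3,7-dimethylnona-2,4,6,8-tetraen-1-ol F5 with the 13E geometry carried over from the stannane. MnO2 oxidation of F5 (CH2Cl2, rt) returns to the route at 17.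

Further compounds
F1 | step 4 | (1R,4R,5S)-1,3,3-trimethyl-5-[(R)-4-methylbenzenesulfinyl]-7-oxabicyclo[2.2.1]heptan-2-one | C[C@]12O[C@H](C(C)(C)C1=O)[C@@H]([S@@](=O)c3ccc(C)cc3)C2
F2 | step 5 | (1R,2R,4R,5S)-2-ethynyl-1,3,3-trimethyl-5-(4-methylbenzenesulfonyl)-7-oxabicyclo[2.2.1]heptan-2-ol | C#C[C@@]1(O)C(C)(C)[C@H]2O[C@]1(C)C[C@@H]2S(=O)(=O)c3ccc(C)cc3
F3 | step 5 | (1R,2R)-2-ethynyl-1,3,3-trimethyl-5-(4-methylbenzenesulfonyl)cyclohex-4-ene-1,2-diol | C#C[C@@]1(O)C(C)(C)C=C(S(=O)(=O)c2ccc(C)cc2)C[C@@]1(C)O
F4 | step 9 | (1R,2R)-2-[(1E,3E,5E)-6-iodo-3-methylhexa-1,3,5-trien-1-yl]-1,3,3-trimethylcyclohexane-1,2-diol | I/C=C/C=C(C)/C=C/[C@@]1(O)C(C)(C)CCC[C@@]1(C)O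
F5 | step 9 | (2E,4E,6E,8E)-9-[(1R,2R)-1,2-dihydroxy-2,6,6-trimethylcyclohexyl]-3,7-dimethylnona-2,4,6,8-tetraen-1-ol | OC/C=C(C)/C=C/C=C(C)/C=C/[C@@]1(O)C(C)(C)CCC[C@@]1(C)O
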